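**Strategy.** Everything rests on cutting the C12–C13 bond of ring C. The precursor is an indane (ring B: C5, C6, C8, C9, C10) whose quaternary C8 is spiro-fused to a 1,2-bis(trimethylsilyloxy)cyclopentene. Two identical CH2 arms (C14, C15) lead to the oxygenated carbons C13 and C16, so C8 is not yet stereogenic; C9 carries a 2-iodoethyl chain and C6 a methyl ester. Fluoride releases an α-silyloxy enolate that alkylates C12 through C13 only on the chain-bearing face. This closes ring C, differentiates C13 (silyl ether) from C16 (ketone) and fixes C8 and C13 at once. C9 is set by catalytic enantioselective reduction; C6 follows by equilibration.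

Key step: step 17

**Remarks on the chemistry**
- Locants are gibberellane locants throughout: ring A is aromatic (C1–C5, C10), C4 bears CH3, and the furan is fused at C2–C3 with its oxygen on C3. C7 is the carboxyl carbon on C6, C11–C12 the chain on C9, C14/C15 the CH2 arms on C8, C13/C16 their oxygenated neighbours, C17 the exocyclic methylene.
- In a 3-oxoindane-1-carboxylate the C6–H (benzylic, α to the ester, conjugated with the C9 carbonyl through the arene) is more acidic than C8–H2, so base would alkylate C6. C6 is therefore built as a malonate carbon and cut down to the mono-ester only after C8 and C9 are in place.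
- The C6 configuration is taken to be under thermodynamic control. Trans to the C9 chain the ester can sit pseudo-axial, clear of the C4 methyl group; the same preference should hold in the tetracycle, so later basic steps should not erode it.
- Assumption: the sense of induction in step 10 is assigned from the accepted face-shielding model of the imidazolidinone iminium ion; the antipodal catalyst would be used if the opposite sense were found.
- Diol 24 (two facial cis isomers) and dione 25 (largely enolised) are carried as mixtures that converge at 26.

**Route**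

Step 1
Reactants: 1 3-bromo-2-methylphenol; 2 paraformaldehyde
Product: 3 4-bromo-2-hydroxy-3-methylbenzaldehyde
Conditions: MgCl2, Et3N, (CH2O)n, MeCN, reflux
Reagents that add atoms: paraformaldehyde 2, C=O
Why: Magnesium-phenoxide-directed ortho-formylation (Casnati–Skattebøl type) can only strike the single free ortho position of the phenol, the carbon that later carries the furan ring.

Step 2
Reactants: 3 4-bromo-2-hydroxy-3-methylbenzaldehyde; 4 ethyl diazoacetate
Product: 6 ethyl 6-bromo-7-methylbenzofuran-3-carboxylate, via hemiacetal 5 (not isolated)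
Conditions: HBF4·OEt2 (10 mol%), CH2Cl2, rt; then conc. H2SO4
Reagents that add atoms: ethyl diazoacetate 4, CCOC(=O)C=[N+]=[N-]
Why: Acid-catalysed addition of the diazo ester to the aldehyde with 1,2-aryl shift and loss of N2 gives a formyl arylacetate that the phenol traps as a hemiacetal, and dehydration then gives the benzofuran-3-carboxylate, a known salicylaldehyde-to-benzofuran annulation.

Step 3
Reactants: 6 ethyl 6-bromo-7-methylbenzofuran-3-carboxylate; 7 dimethyl malonate
Product: 8 dimethyl 2-[3-(ethoxycarbonyl)-7-methylbenzofuran-6-yl]malonate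
Conditions: Pd2(dba)3 (1 mol%), P(t-Bu)3·HBF4, K3PO4, toluene, 80 °C
Reagents that add atoms: dimethyl malonate 7, COC(=O)CC(=O)OC
Why: Palladium-catalysed α-arylation of a malonate with a bulky electron-rich phosphine tolerates the ortho methyl group and installs C6 as a malonate carbon, which after the next step has no hydrogen left to compete with C8.

Step 4
Reactants: 8 dimethyl 2-[3-(ethoxycarbonyl)-7-methylbenzofuran-6-yl]malonate; 9 tert-butyl bromoacetate
Product: 10 1-tert-butyl 2,2-dimethyl 2-[3-(ethoxycarbonyl)-7-methylbenzofuran-6-yl]ethane-1,2,2-tricarboxylate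
Conditions: NaH, THF, 0 °C to rt
Reagents that add atoms: tert-butyl bromoacetate 9, CC(C)(C)OC(=O)CBr
Why: The stabilised arylmalonate anion undergoes SN2 alkylation with the α-bromo ester, bringing in C8 and C9 as an acid-labile tert-butyl ester that can be unmasked beside the methyl and ethyl esters.

Step 5
Reactants: 10 1-tert-butyl 2,2-dimethyl 2-[3-(ethoxycarbonyl)-7-methylbenzofuran-6-yl]ethane-1,2,2-tricarboxylate
Product: 12 indanone triester (C9 ketone; C8 methylene; C6 gem-diester), via carboxylic acid 11 (not isolated)
Conditions: Eaton's reagent (P2O5 in MeSO3H), 50 °C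
Reagents that add atoms: none
Why: Strong acid cleaves the tert-butyl ester and the derived acylium ion closes ring B by intramolecular Friedel–Crafts acylation at C10, the only free ortho position and the one para to the furan oxygen.

Step 6
Reactants: 12 indanone triester; 13 allyl bromide
Product: 14 8,8-diallyl indanone triester
Conditions: NaH (2.5 equiv), allyl bromide (3 equiv), THF–DMF, 0 to 40 °C
Reagents that add atoms: allyl bromide 13, C=CCBr
Why: C8 is now the only enolisable position, so twofold enolate C-allylation is regiochemically unambiguous, and any O-allyl enol ether formed in the second round would return to the C-allyl product by Claisen rearrangement on warming.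

Step 7
Reactants: 14 8,8-diallyl indanone triester
Product: 15 spiro-cyclopentene keto triester
Conditions: second-generation Grubbs catalyst (H2IMes)(PCy3)Cl2Ru=CHPh (2 mol%), CH2Cl2, 40 °C
Reagents that add atoms: none
Why: Ring-closing metathesis of a gem-diallyl unit is favoured by the quaternary centre and gives the spiro cyclopent-3-ene in which C14 and C15 are related by the mirror plane of ring B.

Step 8
Reactants: 15 spiro-cyclopentene keto triester; 16 vinylmagnesium bromide
Product: 17 racemic 9-hydroxy-9-vinyl spiro triester
Conditions: CeCl3, THF, −78 °C; aq. NH4Cl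
Reagents that add atoms: vinylmagnesium bromide 16, C=C[Mg]Br
Why: The ketone has no α-hydrogen and the organocerium reagent derived from the Grignard reagent should add 1,2 to it faster than to the hindered or conjugated esters, giving a tertiary allylic alcohol whose C9 centre is erased in the next step.

Step 9
Reactants: 17 racemic 9-hydroxy-9-vinyl spiro triester
Product: 18 (Z)-enal (C9=C11, formyl C12 on the side of aromatic C1–H)
Conditions: pyridinium chlorochromate C5H5NH[CrO3Cl], 4 Å sieves, CH2Cl2, rt
Reagents that add atoms: pyridinium chlorochromate, [O-][Cr](=O)(=O)Cl.c1cc[nH+]cc1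
Why: Babler–Dauben oxidative transposition proceeds by [3,3] shift of the allylic chromate ester, which transfers oxygen to C12 and places the C9=C11 bond in conjugation with the arene, the formyl group taking the arene side because the other side is blocked by the C14 and C15 methylenes.

Step 10
Reactants: 18 (Z)-enal
Product: 20 (9R)-alcohol gem-diester, via aldehyde 19 (not isolated)
Conditions: (S)-2-tert-butyl-3-methylimidazolidin-4-one·CF3CO2H (20 mol%), Hantzsch ester, CHCl3, −30 °C; then NaBH4, EtOH, 0 °C
Reagents that add atoms: none
Why: Iminium-catalysed enantioselective transfer hydrogenation delivers hydride from the dihydropyridine to the face of C9 left open by the tert-butyl group of the catalyst, and because 18 is mirror-symmetric the catalyst alone should set the (9R) centre before borohydride reduces the aldehyde chemoselectively.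

Step 11
Reactants: 20 (9R)-alcohol gem-diester
Product: 22 (6R,9R)-alcohol mono-ester (ester trans to the chain), via cis ester epimer 21 (not isolated)
Conditions: LiCl, H2O, DMSO, 140 °C; then DBU, 80 °C
Reagents that add atoms: none
Why: Krapcho dealkoxycarbonylation removes one malonate ester by chloride attack at its methyl group and decarboxylation, and base equilibration of the resulting benzylic ester should place it trans to the C9 chain, where it sits pseudo-axial and clear of the C4 methyl group while the chain stays pseudo-equatorial.

Step 12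
Reactants: 22 (6R,9R)-alcohol mono-ester
Product: 23 (6R,9R)-mesylate
Conditions: MsCl, Et3N, CH2Cl2, 0 °C
Reagents that add atoms: methanesulfonyl chloride, CS(=O)(=O)Cl
Why: Sulfonylation of the primary alcohol gives a leaving-group precursor that, unlike an iodide, is inert to osmium tetroxide, hypervalent iodine and zinc in the next three steps.

Step 13
Reactants: 23 (6R,9R)-mesylate
Product: 24 (6R,9R)-mesylate cis-13,16-diol
Conditions: OsO4 (2 mol%), NMO, acetone–H2O, rt
Reagents that add atoms: osmium tetroxide (catalytic oxygen carrier), O=[Os](=O)(=O)=O; N-methylmorpholine N-oxide, C[N+]1([O-])CCOCC1; water, O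
Why: Catalytic syn-dihydroxylation under Upjohn conditions takes the unhindered cis-disubstituted alkene in preference to the electron-poor furan double bond, and both facial diastereomers are carried on because they converge in step 14.

Step 14
Reactants: 24 (6R,9R)-mesylate cis-13,16-diol
Product: 25 (6R,9R)-mesylate 13,16-dione
Conditions: IBX (3 equiv), DMSO, rt
Reagents that add atoms: none
Why: 2-Iodoxybenzoic acid oxidises vicinal diols to 1,2-diketones without C–C cleavage under neutral conditions that leave the mesylate and the C6 centre untouched.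

Step 15
Reactants: 25 (6R,9R)-mesylate 13,16-dione
Product: 26 (6R,9R)-mesylate 13,16-bis(trimethylsilyl) enediol ether
Conditions: Zn dust, Me3SiCl, THF, 0 °C to rt; filtration, non-aqueous work-up
Reagents that add atoms: chlorotrimethylsilane, C[Si](C)(C)Cl
Why: Reductive silylation of a 1,2-dione by zinc in the presence of the chlorosilane traps the enediolate on both oxygens, and since either enol tautomer of 25 leads to the same tetrasubstituted enediol ether the position of the double bond is unambiguous.

Step 16
Reactants: 26 (6R,9R)-mesylate 13,16-bis(trimethylsilyl) enediol ether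
Product: 27 (6R,9R)-iodide 13,16-bis(trimethylsilyl) enediol ether
Conditions: NaI, dry acetone, rt, dark; pentane trituration
Reagents that add atoms: sodium iodide, [Na+].[I-]
Why: Finkelstein exchange of the primary mesylate is neutral and anhydrous, so the silyl enol ethers should survive, and it supplies the better leaving group for a cyclisation that must outrun proton transfer.

Step 17
Reactants: 27 (6R,9R)-iodide 13,16-bis(trimethylsilyl) enediol ether
Product: 29 tetracyclic 13-trimethylsilyloxy 16-ketone, via tetrabutylammonium enolate 28 (not isolated)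
Conditions: Bu4N[Ph3SiF2] (1.05 equiv), THF, 0.005 M, −40 °C to rt; pH 7 buffer
Reagents that add atoms: none
Why: Anhydrous fluoride removes one trimethylsilyl group to give an ammonium α-silyloxy enolate, and fast 1,4-silyl transfer between the two oxygens lets the charge sit on either of them before C–C bond formation, so the reactive O16 enolate is always available. The closest known reaction type is the fluoride-triggered C-alkylation of enolates released from 1,2-bis(silyloxy)cycloalkenes, combined with bicyclo[3.2.1]octanone formation by intramolecular alkylation of a cyclopentanone enolate. Ring C closes in a 6-exo-tet mode with the enolate double bond outside the forming ring, C13 displacing iodide from C12. C13 is fixed because only the enediol carbon on the arm syn to the C11–C12 chain can reach C12, so the (9R) centre dictates it through the tether, and C8 becomes stereogenic as a consequence of the same choice between its two arms. The step needs arm selectivity and C- over O-alkylation: the first is geometric and the second follows from the six-membered carbocyclic transition state being preferred to the seven-membered one through oxygen, while high dilution, a single equivalent of fluoride and the poor orbital alignment of the pseudo-equatorial C6–H should hold back intermolecular reaction, loss of the second silyl group and proton transfer.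

Step 18
Reactants: 29 tetracyclic 13-trimethylsilyloxy 16-ketone; 30 methyltriphenylphosphonium bromide
Product: 31 13-trimethylsilyloxy 16-methylene diester
Conditions: Ph3PCH3Br (4 equiv), KOt-Bu (3.8 equiv), THF, 0 °C to rt
Reagents that add atoms: methylenetriphenylphosphorane (from 30), C=P(c1ccccc1)(c1ccccc1)c1ccccc1
Why: Wittig methylenation is established for hindered bicyclo[3.2.1]octanones bearing a fully substituted oxygenated α-carbon, the silyl ether prevents α-ketol rearrangement under the basic conditions, and any epimerisation at C6 should return to the favoured pseudo-axial ester.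

Step 19
Reactants: 31 13-trimethylsilyloxy 16-methylene diester
Product: 32 pharbinilic acid
Conditions: LiOH, THF–MeOH–H2O, 50 °C; then 1 M HCl to pH 3, 0 °C
Reagents that add atoms: lithium hydroxide, [Li+].[OH-]; water, O
Why: Aqueous hydroxide cleaves the tertiary trimethylsilyl ether and saponifies both esters in one operation with C6 held in its thermodynamically preferred configuration, and brief cold acidification avoids acid-induced rearrangement of the 13-hydroxy-16-ene unit.

**Compound list**

1 | 3-bromo-2-methylphenol | Cc1c(O)cccc1Br | starting material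
2 | paraformaldehyde (shown as its monomer) | C=O | starting material
3 | 4-bromo-2-hydroxy-3-methylbenzaldehyde | O=Cc1ccc(Br)c(C)c1O | intermediate
4 | ethyl diazoacetate | CCOC(=O)C=[N+]=[N-] | starting material
5 | ethyl 6-bromo-2-hydroxy-7-methyl-2,3-dihydrobenzofuran-3-carboxylate (hemiacetal, diastereomer mixture) | CCOC(=O)C1C(O)Oc2c(C)c(Br)ccc12 | intermediate (not isolated)
6 | ethyl 6-bromo-7-methylbenzofuran-3-carboxylate | CCOC(=O)c1coc2c(C)c(Br)ccc12 | intermediate
7 | dimethyl malonate | COC(=O)CC(=O)OC | starting material
8 | dimethyl 2-[3-(ethoxycarbonyl)-7-methylbenzofuran-6-yl]malonate | CCOC(=O)c1coc2c(C)c(C(C(=O)OC)C(=O)OC)ccc12 | intermediate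
9 | tert-butyl bromoacetate | CC(C)(C)OC(=O)CBr | starting material
10 | 1-tert-butyl 2,2-dimethyl 2-[3-(ethoxycarbonyl)-7-methylbenzofuran-6-yl]ethane-1,2,2-tricarboxylate | CCOC(=O)c1coc2c(C)c(C(CC(=O)OC(C)(C)C)(C(=O)OC)C(=O)OC)ccc12 | intermediate
11 | 3-[3-(ethoxycarbonyl)-7-methylbenzofuran-6-yl]-4-methoxy-3-(methoxycarbonyl)-4-oxobutanoic acid | CCOC(=O)c1coc2c(C)c(C(CC(=O)O)(C(=O)OC)C(=O)OC)ccc12 | intermediate (not isolated)
12 | indanone triester: 3-ethyl 7,7-dimethyl 8-methyl-5-oxo-5,6-dihydro-7H-indeno[5,6-b]furan-3,7,7-tricarboxylate (C9 ketone, C8 methylene, C6 gem-diester) | O=C1c2cc3c(C(=O)OCC)coc3c(C)c2C(C(=O)OC)(C(=O)OC)C1 | intermediate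
13 | allyl bromide | C=CCBr | starting material
14 | 8,8-diallyl indanone triester (12 with two allyl groups on C8) | O=C1c2cc3c(C(=O)OCC)coc3c(C)c2C(C(=O)OC)(C(=O)OC)C1(CC=C)CC=C | intermediate
15 | spiro-cyclopentene keto triester (12 with C8 spiro-fused to cyclopent-3-ene through C14 and C15) | O=C1c2cc3c(C(=O)OCC)coc3c(C)c2C(C(=O)OC)(C(=O)OC)C14CC=CC4 | intermediate
16 | vinylmagnesium bromide | C=C[Mg]Br | starting material
17 | racemic 9-hydroxy-9-vinyl spiro triester | C=CC1(O)c2cc3c(C(=O)OCC)coc3c(C)c2C(C(=O)OC)(C(=O)OC)C14CC=CC4 | intermediate
18 | (Z)-enal: spiro triester with C9=C11–C12HO, formyl group on the side of aromatic C1–H | O=C/C=C1\c2cc3c(C(=O)OCC)coc3c(C)c2C(C(=O)OC)(C(=O)OC)C14CC=CC4 | intermediate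
19 | (9R)-aldehyde: spiro triester with C9–H and a CH2CHO chain | O=CC[C@H]1c2cc3c(C(=O)OCC)coc3c(C)c2C(C(=O)OC)(C(=O)OC)C14CC=CC4 | intermediate (not isolated)
20 | (9R)-alcohol gem-diester: spiro triester with C9–H and a CH2CH2OH chain | OCC[C@H]1c2cc3c(C(=O)OCC)coc3c(C)c2C(C(=O)OC)(C(=O)OC)C14CC=CC4 | intermediate
21 | (6S,9R)-alcohol mono-ester, C6 ester cis to the C9 chain | OCC[C@H]1c2cc3c(C(=O)OCC)coc3c(C)c2[C@@H](C(=O)OC)C14CC=CC4 | intermediate (not isolated)
22 | (6R,9R)-alcohol mono-ester, C6 ester trans to the C9 chain | OCC[C@H]1c2cc3c(C(=O)OCC)coc3c(C)c2[C@H](C(=O)OC)C14CC=CC4 | intermediate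
23 | (6R,9R)-mesylate (methanesulfonate of 22) | CS(=O)(=O)OCC[C@H]1c2cc3c(C(=O)OCC)coc3c(C)c2[C@H](C(=O)OC)C14CC=CC4 | intermediate
24 | (6R,9R)-mesylate cis-13,16-diol (both facial isomers; carbinol configurations left open) | CS(=O)(=O)OCC[C@H]1c2cc3c(C(=O)OCC)coc3c(C)c2[C@H](C(=O)OC)C14CC(O)C(O)C4 | intermediate
25 | (6R,9R)-mesylate 13,16-dione (drawn as diketone; largely enolised) | CS(=O)(=O)OCC[C@H]1c2cc3c(C(=O)OCC)coc3c(C)c2[C@H](C(=O)OC)C14CC(=O)C(=O)C4 | intermediate
26 | (6R,9R)-mesylate 13,16-bis(trimethylsilyl) enediol ether | CS(=O)(=O)OCC[C@H]1c2cc3c(C(=O)OCC)coc3c(C)c2[C@H](C(=O)OC)C14CC(O[Si](C)(C)C)=C(O[Si](C)(C)C)C4 | intermediate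
27 | (6R,9R)-iodide 13,16-bis(trimethylsilyl) enediol ether (precursor of the key step) | ICC[C@H]1c2cc3c(C(=O)OCC)coc3c(C)c2[C@H](C(=O)OC)C14CC(O[Si](C)(C)C)=C(O[Si](C)(C)C)C4 | intermediate
28 | tetrabutylammonium enolate: O16 oxyanion, C13 silyl ether on the arm syn to the chain | [O-]C1=C(O[Si](C)(C)C)C[C@@]2(C1)[C@@H](CCI)c1cc3c(C(=O)OCC)coc3c(C)c1[C@@H]2C(=O)OC.CCCC[N+](CCCC)(CCCC)CCCC | intermediate (not isolated)
29 | (6R,8R,9R,13S)-13-trimethylsilyloxy 16-ketone with rings C and D closed (product of the key step) | O=C1C[C@]23C[C@@]1(O[Si](C)(C)C)CC[C@H]2c1cc2c(C(=O)OCC)coc2c(C)c1[C@@H]3C(=O)OC | intermediate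
30 | methyltriphenylphosphonium bromide | C[P+](c1ccccc1)(c1ccccc1)c1ccccc1.[Br-] | starting material
31 | (6R,8S,9R,13S)-13-trimethylsilyloxy 16-methylene diester | C=C1C[C@]23C[C@@]1(O[Si](C)(C)C)CC[C@H]2c1cc2c(C(=O)OCC)coc2c(C)c1[C@@H]3C(=O)OC | intermediate
32 | pharbinilic acid, (6R,8S,9R,13S) | C=C1C[C@]23C[C@@]1(O)CC[C@H]2c1cc2c(C(=O)O)coc2c(C)c1[C@@H]3C(=O)O | target

**Step count.** Total: 19 steps. Longest linear sequence: 19 steps (the route is linear from 1).

**Steps most likely to fail**

Step 17 (ring C closure). Proton transfer from C6–H or adventitious water to the α-silyloxy enolate may outrun C–C bond formation, which would desilylate the substrate or, through the C6 ester enolate, close C6 onto C12. O-alkylation through a seven-membered transition state and loss of the second silyl group followed by α-ketol rearrangement are the other ways it can go astray. The fallback removes the acidic C6–H from the cyclisation substrate by postponing the dealkoxycarbonylation. It sets out from alcohol 20. Mesylation gives gem-diester mesylate F1, dihydroxylation gives diol F2, IBX oxidation gives dione F3, Zn/Me3SiCl gives bis(trimethylsilyl) enediol ether F4, and NaI gives iodide F5. Fluoride then releases gem-diester enolate F6, which closes to tetracyclic gem-diester ketone F7, and Wittig methylenation gives 16-methylene gem-diester F8. LiCl in wet DMSO removes one ester, and the 6-epimer F9 formed alongside is equilibrated with DBU. The route is rejoined at 31.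

Step 10 (enantioselective reduction). Hydride transfer to the doubly substituted, neopentyl-like C9 of the iminium ion may be slow, which would allow background reduction, low conversion or insufficient facial discrimination. The fallback replaces organocatalytic hydride transfer by hydroxyl-directed hydrogenation. It sets out from enal 18, which is reduced 1,2 under Luche conditions (NaBH4, CeCl3, MeOH) to (Z)-allylic alcohol F10. Hydrogenation with Ru(OAc)2[(R)-BINAP] and H2 in MeOH should then set C9 and leave the isolated cyclopentene untouched; the BINAP enantiomer is chosen by analogy with the known facial rule for geometrically defined allylic alcohols. The route is rejoined at alcohol 20.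

Step 15 (reductive bis-silylation). Reduction of the enolised dione may be incomplete, the enol may be silylated without reduction, or the enediol ether may hydrolyse during isolation. The fallback avoids the dione. It sets out from diol 24, which stannylene-mediated mono-oxidation (Bu2SnO, then NBS) converts into acyloin F11 as a mixture of regio- and stereoisomers. Soft enolisation with Me3SiOTf and Et3N under equilibrating conditions should then give the tetrasubstituted enediol ether. The route is rejoined at 26.

**Further compounds**

F1 | step 17 | (9R)-mesylate gem-diester | CS(=O)(=O)OCC[C@H]1c2cc3c(C(=O)OCC)coc3c(C)c2C(C(=O)OC)(C(=O)OC)C14CC=CC4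
F2 | step 17 | (9R)-mesylate gem-diester cis-13,16-diol | CS(=O)(=O)OCC[C@H]1c2cc3c(C(=O)OCC)coc3c(C)c2C(C(=O)OC)(C(=O)OC)C14CC(O)C(O)C4
F3 | step 17 | (9R)-mesylate gem-diester 13,16-dione | CS(=O)(=O)OCC[C@H]1c2cc3c(C(=O)OCC)coc3c(C)c2C(C(=O)OC)(C(=O)OC)C14CC(=O)C(=O)C4
F4 | step 17 | (9R)-mesylate gem-diester bis(trimethylsilyl) enediol ether | CS(=O)(=O)OCC[C@H]1c2cc3c(C(=O)OCC)coc3c(C)c2C(C(=O)OC)(C(=O)OC)C14CC(O[Si](C)(C)C)=C(O[Si](C)(C)C)C4
F5 | step 17 | (9R)-iodide gem-diester bis(trimethylsilyl) enediol ether | ICC[C@H]1c2cc3c(C(=O)OCC)coc3c(C)c2C(C(=O)OC)(C(=O)OC)C14CC(O[Si](C)(C)C)=C(O[Si](C)(C)C)C4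
F6 | step 17 | tetrabutylammonium enolate of the gem-diester iodide | [O-]C1=C(O[Si](C)(C)C)C[C@@]2(C1)[C@@H](CCI)c1cc3c(C(=O)OCC)coc3c(C)c1C2(C(=O)OC)C(=O)OC.CCCC[N+](CCCC)(CCCC)CCCC
F7 | step 17 | tetracyclic gem-diester 13-trimethylsilyloxy 16-ketone | O=C1C[C@]23C[C@@]1(O[Si](C)(C)C)CC[C@H]2c1cc2c(C(=O)OCC)coc2c(C)c1C3(C(=O)OC)C(=O)OC
F8 | step 17 | tetracyclic gem-diester 13-trimethylsilyloxy 16-methylene compound | C=C1C[C@]23C[C@@]1(O[Si](C)(C)C)CC[C@H]2c1cc2c(C(=O)OCC)coc2c(C)c1C3(C(=O)OC)C(=O)OC
F9 | step 17 | 6-epimer of 31 | C=C1C[C@]23C[C@@]1(O[Si](C)(C)C)CC[C@H]2c1cc2c(C(=O)OCC)coc2c(C)c1[C@H]3C(=O)OC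
F10 | step 10 | (Z)-allylic alcohol of the spiro triester | OC/C=C1\c2cc3c(C(=O)OCC)coc3c(C)c2C(C(=O)OC)(C(=O)OC)C14CC=CC4
F11 | step 15 | (6R,9R)-mesylate acyloin (13/16-hydroxy ketone, isomer mixture) | CS(=O)(=O)OCC[C@H]1c2cc3c(C(=O)OCC)coc3c(C)c2[C@H](C(=O)OC)C14CC(O)C(=O)C4
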